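You have 3 questions and one sum to do for them.

- midnight: starting complex 37 mM; incoming ligand 25.9 mM (fed, over 30 min); the very flask that is asked about, followed so far
- flask: starting complex 37 mM; incoming ligand 25.9 mM (fed, over 30 min); time 12 h

midnight run (percent of the starting complex charged)

| time / h | complex with one exchanged / % | side product / % |
|---|---|---|
| 0.500 | 4.0 | 0.2 |
| 1.50 | 15.3 | 1.8 |
| 3.00 | 23.7 | 7.4 |
| 4.00 | 26.1 | 11.4 |
| 6.00 | 28.1 | 19.0 |

(standard deviation of a reading: 0.3 percentage points)

- at 12 h, what has stopped the reaction, if anything has (it is still moving / all of the starting complex has reacted / the incoming ligand has run out first)
- how much complex with one exchanged there is at 12 h, in percent of the starting complex charged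
- how much side product there is at 12 h, in percent of the starting complex charged

- in percentages every species weighs as the starting complex in it: one side product counts as two
- the reaction counts as stopped when no species that holds the starting complex changes by six tenths of a point or more over the second half of the time

Work in fractions of the complex charge. The ligand charge is 70.0% of it, so the ligand is the limiting reagent of the exchange. The feed lasts 30 min against the 6.00 h of the last reading, so count the ligand as charged at the start. Let x be the ligand used, and assume it equals the summed readings of complex with one exchanged and side product. Then complex left is one minus x and ligand left is 70.0% minus x, and x grows as a constant K times those two.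

Integrating that rate gives a plain rule: the logarithm of complex left over ligand left climbs in a straight line, with slope K times the gap between the charges, 30.0%. That ratio starts at 1.43. At 6.00 h, x is 47.1%, so the ratio has grown by a factor 1.62. This gives K = 0.267 h⁻¹, the ligand clock, a second-order constant in fractions of the charge.

Twice the time squares that factor, so at 12 h x is 59.0%, with 15.7% of the ligand left. That is 12 percentage points gained over the second half, so the flask is still moving. Complex with one exchanged gained 2 points between 4.00 h and 6.00 h; hold it near 28.1%, and side product comes to about 30.9%.

The forecast also says it is still moving, but puts complex with one exchanged at 23.5% (21% to 26.5%) and side product higher, at 36.5% (33.5% to 39.5%): “Stepping the side product forward gives about 36%”.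

The flask's answer is it is still moving, with 27.2% of complex with one exchanged and 34.8% of side product. Side product lies inside the forecast's range, complex with one exchanged 0.70 points above the top of its range, and both forecast values are right within the tolerance.

    starting complex + incoming ligand → leaving ligand + complex with one exchanged (k = 0.110 M⁻¹ min⁻¹)
    starting complex + complex with one exchanged → side product (k = 0.0550 M⁻¹ min⁻¹)
    complex with two exchanged + incoming ligand → leaving ligand + complex with three exchanged (k = 0.0390 M⁻¹ min⁻¹)
    complex with one exchanged + incoming ligand → leaving ligand + complex with two exchanged (k = 0.0430 M⁻¹ min⁻¹)

The first exchange had 82% of its turnover behind it by 6.00 h, while the ligand fell to 33.7% of its charge. Side product kept forming beside it from starting complex and complex with one exchanged, the latter standing at 28.4% then. The clock's 15.7% of ligand left at 12 h stands against 16% in the flask, while the two products sum to 62.0%, above the clock's 59.0%.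

Read the same flask at 20 h: K gives x = 65.1%, so 7.00% of the ligand left. The computed flask holds 7.6% of it, with 23.3% of complex with one exchanged and 47.4% of side product.

The runs come from a simulation on assumed constants; noise was put on by code.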